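Whatever happens, solid substrate, dissolved substrate, target (solid product counted in) and quenched substrate add up to the charge of solid substrate; partner and side product hold none of it. In the new flask the solid substrate is the limiting reagent against partner.

| setting | teal | violet | flask |
|---|---|---|---|
| solid substrate | 20 mM | 20 mM | 20 mM |
| partner | 25 mM | 38 mM | 50.0 mM |
| protic impurity | 20 mM | 20 mM | 20.0 mM |
| remark | run made earlier | run made earlier |  |
| time |  |  | 3.0 d |

- teal (time / h: solid substrate / %, target / %): 3.00: 3, 23; 6.00: 0, 30; 10.0: 2, 36; 15.0: 0, 33; 25.0: 3, 35; 40.0: 0, 36
- violet (time / h: solid substrate / %, target / %): 8.00: 2, 38; 15.0: 0, 37; 20.0: 1, 39; 30.0: 0, 43; 40.0: 0, 42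

(readings scatter by 1.5 percentage points)

- for target the solid product is counted in
- as a solid, counted per litre of solution: solid substrate, solid product
- reactions considered so far: solid product <-> target; solid substrate + protic impurity -> quenched substrate; dissolved substrate + partner -> target; solid substrate <-> dissolved substrate; partner -> side product
- at the start none of the solid substrate is in solution
- what has only dissolved of solid substrate counts as not reacted
- the reaction counts as stopped when no species that holds the solid substrate changes by six tenths of a point or more over the second half of the time

* at 3.0 d, what has stopped the reaction, if anything has (for what has run out or reacted, a solid counts together with what of it has only dissolved) (all of the solid substrate has reacted / it is still moving)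
* part of the solid substrate that has turned into other species by 3.0 d (what has only dissolved does not count)
* the target standing at 3.0 d, as a percentage of the solid substrate charged

The readings form a ladder. The solid goes first: the teal run reads 3% of it at 3.00 h and 0% at 6.00 h. Target comes next: in the teal run it reads 36% at 10.0 h and 36% at 40.0 h, and in the violet run 43% at 30.0 h and 42% at 40.0 h. The asked time of 3.0 d is longer than either run, so the new flask should stand on its plateau by then.

On the plateau the balance is a subtraction. Taking the last violet target from the charge leaves 58.0%. This is the toll, the part of the charge standing as anything but target; the teal run's reads 64.0%. The step that makes quenched substrate has no partner in it, so the reckoning here carries the violet toll over to the new flask, although the teal toll reads 6 percentage points above it and both carry the scatter of their readings. That gives target near 42.0%, and, if the whole toll is quenched substrate and one impurity is spent per substrate quenched, 42.0% of the protic impurity left.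

The forecast, judging that “Yield therefore rises only weakly with partner”, says all of the solid substrate has reacted, with 98% converted and 45% target, which stands 3 points above this reckoning.

In the flask, all of the solid substrate has reacted, with 99.8% converted and 41.8% target.

    solid product ⇌ target, rate k1*(cs1 - [target]) while solid is left; crystals form when [target] > cs1 (solubility = 3.60 mM, k = 0.0455 /s)
    solid substrate + protic impurity → quenched substrate (k = 0.0396 /M/s)
    dissolved substrate + partner → target (k = 0.00576 /M/s)
    solid substrate ⇌ dissolved substrate, rate k4*(cs4 - [dissolved substrate]) while solid is left; crystals form when [dissolved substrate] > cs4 (solubility = 9.70 mM, k = 3.82 × 10⁻⁴ /s)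
    partner → side product (k = 4.25 × 10⁻⁵ /s)

The forecast's three answers stand within their margins. The flask's toll is 58.2%, of which 58.0% is quenched substrate, and protic impurity stands at 42.0% of its charge. The neighbouring flask, charged with 12 mM of solid substrate and otherwise the same, reads 48.8% target, so its toll is 51.2%. Counted whole as quenched substrate, that toll comes to 6.14 mM of the smaller charge, which reckons 69.3% of the protic impurity left. The neighbouring flask holds 69.4% of its protic impurity.

(The readings were computed for substances that don't exist; scatter was added.)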